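## Retrosynthetic overview

1. Target ⇐ unmasking of the two primary alcohols (silyl ether, ethoxyethyl acetal) of a protected butenolide.
2. Ring B (butenolide) ⇐ ketenylidene-ylide (Bestmann) annulation of an α-hydroxy ketone; the lactone and a fused oxaphosphetane close in the same operation, then Ph3PO is lost.
3. Skipped diene ⇐ ruthenium-catalysed alkene–alkyne (Alder-ene) coupling of a homoallylic tertiary alcohol with an internal alkyne; it joins the two halves and sets the E- and the Z-olefin at once.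
4. Alkyne half ⇐ methyl (S)-glycidate (lactone stereocentre) + silyl propargyl ether, then Weinreb amide and an alkoxymethyllithium. Alkene half ⇐ asymmetric allylboration of dihydro-β-ionone (tertiary carbinol).
5. Ring order: ring A (trimethylcyclohexene) is bought with dihydro-β-ionone; ring B is the only ring built, in step 7.

Assumption: (R)-3,3′-dibromo-BINOL is taken to give the (S)-carbinol 3; if the facial sense on this ketone is the opposite, its commercial enantiomer is used with no other change.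
Assumption: compounds carrying the 1-ethoxyethyl acetal are epimer mixtures at the acetal carbon (left undefined in the SMILES); that centre is removed in step 8.

## Route

Step 1
Reactants: 1 4-(2,6,6-trimethylcyclohex-1-en-1-yl)butan-2-one (dihydro-β-ionone); 2 allyldiisopropoxyborane
Product: 3 (4S)-4-methyl-6-(2,6,6-trimethylcyclohex-1-en-1-yl)hex-1-en-4-ol
Conditions: (R)-3,3′-Br2-BINOL (15 mol%), PhCF3/PhMe 3:1, −35 °C; aqueous work-up
Reagents that add atoms: none
Why: Chiral-diol-catalysed asymmetric allylboration of a ketone (Schaus type), in which exchange of one isopropoxy group for the BINOL gives a chiral allylboronate that transfers allyl through a closed chair transition state to one face of the methyl ketone and so sets the (S)-tertiary carbinol.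

Step 2
Reactants: 4 (tributylstannyl)methanol
Product: 5 tributyl[(1-ethoxyethoxy)methyl]stannane
Conditions: ethyl vinyl ether, PPTS (cat.), CH2Cl2, 0 °C to rt
Reagents that add atoms: ethyl vinyl ether, C=COCC
Why: Acid-catalysed addition of the alcohol to the enol ether (acetal protection) gives the Still-type hydroxymethyl-anion precursor; no relevant stereocentre is formed.

Step 3
Reactants: 6 tert-butyldimethyl(prop-2-yn-1-yloxy)silane; 7 methyl (2S)-oxirane-2-carboxylate (methyl (S)-glycidate)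
Product: 9 methyl (2S)-6-{[tert-butyl(dimethyl)silyl]oxy}-2-hydroxyhex-4-ynoate, via lithium acetylide 8 (not isolated)
Conditions: n-BuLi, THF, −78 °C; BF3·OEt2; then 7, −78 °C; aq. NH4Cl
Reagents that add atoms: none
Why: BF3-promoted opening of a terminal epoxide by a lithium acetylide (Yamaguchi–Hirao type) occurs at the unsubstituted C3 of the glycidate, so the C2–O bond and its (S)-configuration are kept and become the lactone stereocentre.

Step 4
Reactants: 9 methyl (2S)-6-{[tert-butyl(dimethyl)silyl]oxy}-2-hydroxyhex-4-ynoate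
Product: 10 (2S)-6-{[tert-butyl(dimethyl)silyl]oxy}-2-hydroxy-N-methoxy-N-methylhex-4-ynamide
Conditions: MeNHOMe·HCl, i-PrMgCl, THF, −20 to 0 °C
Reagents that add atoms: N,O-dimethylhydroxylamine hydrochloride, CNOC.Cl
Why: Weinreb amide formation by aminolysis of the ester with the chloromagnesium amide; the hydroxyl sits as its magnesium alkoxide and the adjacent stereocentre is not touched.

Step 5
Reactants: 10 (2S)-6-{[tert-butyl(dimethyl)silyl]oxy}-2-hydroxy-N-methoxy-N-methylhex-4-ynamide; 5 tributyl[(1-ethoxyethoxy)methyl]stannane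
Product: 12 (3S)-7-{[tert-butyl(dimethyl)silyl]oxy}-1-(1-ethoxyethoxy)-3-hydroxyhept-5-yn-2-one, via (1-ethoxyethoxy)methyllithium 11 (not isolated)
Conditions: 5 (2.6 equiv), n-BuLi (2.5 equiv), THF, −78 °C; then 10, −78 to −50 °C; cold aq. NH4Cl
Reagents that add atoms: none
Why: Tin–lithium exchange gives the α-alkoxymethyllithium (Still reagent), which adds only once to the Weinreb amide because the chelated tetrahedral intermediate survives until the cold quench (one equivalent is spent on the free hydroxyl); the stereocentre is not involved.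

Step 6
Reactants: 12 (3S)-7-{[tert-butyl(dimethyl)silyl]oxy}-1-(1-ethoxyethoxy)-3-hydroxyhept-5-yn-2-one; 3 (4S)-4-methyl-6-(2,6,6-trimethylcyclohex-1-en-1-yl)hex-1-en-4-ol
Product: 13 (3S,5Z,8E,10S)-6-({[tert-butyl(dimethyl)silyl]oxy}methyl)-1-(1-ethoxyethoxy)-3,10-dihydroxy-10-methyl-12-(2,6,6-trimethylcyclohex-1-en-1-yl)dodeca-5,8-dien-2-one
Conditions: [CpRu(MeCN)3]PF6 (10 mol%), 3 (1.3 equiv), acetone, rt
Reagents that add atoms: none
Why: Ruthenium-catalysed alkene–alkyne coupling (Trost Alder-ene type): the ruthenacyclopentene forms the new C–C bond at the alkyne carbon remote from the coordinating free hydroxyl and next to the bulky silyloxymethyl group (the selectivity known for 5-hydroxy-2-alkynoates), β-hydride elimination gives the E-disubstituted olefin, and syn delivery of H and the allyl unit places the silyloxymethyl group cis to the carbinol-bearing chain (Z); no new stereocentre is formed.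

Step 7
Reactants: 13 (3S,5Z,8E,10S)-6-({[tert-butyl(dimethyl)silyl]oxy}methyl)-1-(1-ethoxyethoxy)-3,10-dihydroxy-10-methyl-12-(2,6,6-trimethylcyclohex-1-en-1-yl)dodeca-5,8-dien-2-one; 14 (triphenylphosphoranylidene)ketene (Bestmann ylide)
Product: 17 (5S)-5-[(2Z,5E,7S)-3-({[tert-butyl(dimethyl)silyl]oxy}methyl)-7-hydroxy-7-methyl-9-(2,6,6-trimethylcyclohex-1-en-1-yl)nona-2,5-dien-1-yl]-4-[(1-ethoxyethoxy)methyl]furan-2(5H)-one, via acyl ylide 15 (not isolated), via fused oxaphosphetane 16 (not isolated)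
Conditions: 14 (1.2 equiv), THF, 60 °C
Reagents that add atoms: none
Why: Bestmann ketenylidene annulation: the secondary hydroxyl of the α-hydroxy ketone adds to Ph3P=C=C=O (the tertiary alcohol is far slower), the intramolecular Wittig reaction of the acyl ylide closes the five-membered lactone and the fused four-membered oxaphosphetane together, and loss of Ph3PO leaves the carbonyl necessarily on the ring-oxygen side, with the stereocentre untouched under these base-free conditions.

Step 8
Reactants: 17 (5S)-5-[(2Z,5E,7S)-3-({[tert-butyl(dimethyl)silyl]oxy}methyl)-7-hydroxy-7-methyl-9-(2,6,6-trimethylcyclohex-1-en-1-yl)nona-2,5-dien-1-yl]-4-[(1-ethoxyethoxy)methyl]furan-2(5H)-one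
Product: 18 (5S)-5-[(2Z,5E,7S)-7-hydroxy-3-(hydroxymethyl)-7-methyl-9-(2,6,6-trimethylcyclohex-1-en-1-yl)nona-2,5-dien-1-yl]-4-(hydroxymethyl)furan-2(5H)-one
Conditions: HF·pyridine, pyridine, THF, 0 °C to rt; then PPTS (cat.), MeOH, rt
Reagents that add atoms: none
Why: Buffered fluoride cleavage of the primary silyl ether followed by mild acid-catalysed transacetalisation of the ethoxyethyl ether; neither condition ionises the tertiary allylic alcohol or enolises the butenolide, so both stereocentres and both olefin geometries survive.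

## Compound list

1 | 4-(2,6,6-trimethylcyclohex-1-en-1-yl)butan-2-one (dihydro-β-ionone) | CC(=O)CCC1=C(C)CCCC1(C)C | starting material
2 | allyldiisopropoxyborane (diisopropyl allylboronate) | C=CCB(OC(C)C)OC(C)C | starting material
3 | (4S)-4-methyl-6-(2,6,6-trimethylcyclohex-1-en-1-yl)hex-1-en-4-ol | CC1=C(CC[C@](C)(O)CC=C)C(C)(C)CCC1 | intermediate
4 | (tributylstannyl)methanol | CCCC[Sn](CCCC)(CCCC)CO | starting material
5 | tributyl[(1-ethoxyethoxy)methyl]stannane | CCCC[Sn](CCCC)(CCCC)COC(C)OCC | intermediate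
6 | tert-butyldimethyl(prop-2-yn-1-yloxy)silane | C#CCO[Si](C)(C)C(C)(C)C | starting material
7 | methyl (2S)-oxirane-2-carboxylate | COC(=O)[C@@H]1CO1 | starting material
8 | lithium acetylide of 6 | [Li]C#CCO[Si](C)(C)C(C)(C)C | intermediate
9 | methyl (2S)-6-{[tert-butyl(dimethyl)silyl]oxy}-2-hydroxyhex-4-ynoate | COC(=O)[C@@H](O)CC#CCO[Si](C)(C)C(C)(C)C | intermediate
10 | (2S)-6-{[tert-butyl(dimethyl)silyl]oxy}-2-hydroxy-N-methoxy-N-methylhex-4-ynamide | CON(C)C(=O)[C@@H](O)CC#CCO[Si](C)(C)C(C)(C)C | intermediate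
11 | (1-ethoxyethoxy)methyllithium | [Li]COC(C)OCC | intermediate
12 | (3S)-7-{[tert-butyl(dimethyl)silyl]oxy}-1-(1-ethoxyethoxy)-3-hydroxyhept-5-yn-2-one | CCOC(C)OCC(=O)[C@@H](O)CC#CCO[Si](C)(C)C(C)(C)C | intermediate
13 | (3S,5Z,8E,10S)-6-({[tert-butyl(dimethyl)silyl]oxy}methyl)-1-(1-ethoxyethoxy)-3,10-dihydroxy-10-methyl-12-(2,6,6-trimethylcyclohex-1-en-1-yl)dodeca-5,8-dien-2-one | CC1=C(CC[C@](C)(O)/C=C/C/C(=C/C[C@H](O)C(=O)COC(C)OCC)CO[Si](C)(C)C(C)(C)C)C(C)(C)CCC1 | intermediate
14 | (triphenylphosphoranylidene)ketene | O=C=C=P(c1ccccc1)(c1ccccc1)c1ccccc1 | starting material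
15 | acyl ylide: (triphenylphosphoranylidene)acetate ester of the secondary hydroxyl of 13 | CC1=C(CC[C@](C)(O)/C=C/C/C(=C/C[C@H](OC(=O)C=P(c2ccccc2)(c2ccccc2)c2ccccc2)C(=O)COC(C)OCC)CO[Si](C)(C)C(C)(C)C)C(C)(C)CCC1 | intermediate
16 | fused oxaphosphetane: γ-lactone whose C3–C4 bond is shared with a 1,2-oxaphosphetane (PPh3 on C3, O on C4) | CC1=C(CC[C@](C)(O)/C=C/C/C(=C/C[C@@H]2OC(=O)C3C2(COC(C)OCC)OP3(c2ccccc2)(c2ccccc2)c2ccccc2)CO[Si](C)(C)C(C)(C)C)C(C)(C)CCC1 | intermediate
17 | (5S)-5-[(2Z,5E,7S)-3-({[tert-butyl(dimethyl)silyl]oxy}methyl)-7-hydroxy-7-methyl-9-(2,6,6-trimethylcyclohex-1-en-1-yl)nona-2,5-dien-1-yl]-4-[(1-ethoxyethoxy)methyl]furan-2(5H)-one | CC1=C(CC[C@](C)(O)/C=C/C/C(=C/C[C@@H]2OC(=O)C=C2COC(C)OCC)CO[Si](C)(C)C(C)(C)C)C(C)(C)CCC1 | intermediate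
18 | (5S)-5-[(2Z,5E,7S)-7-hydroxy-3-(hydroxymethyl)-7-methyl-9-(2,6,6-trimethylcyclohex-1-en-1-yl)nona-2,5-dien-1-yl]-4-(hydroxymethyl)furan-2(5H)-one | CC1=C(CC[C@](C)(O)/C=C/C/C(=C/C[C@@H]2OC(=O)C=C2CO)CO)C(C)(C)CCC1 | target

## Step count and risks

Total step count: 8. Longest linear sequence: 6 steps (steps 3 to 8).

Three steps most likely to fail:

**Step 1 (enantioselectivity on a methyl / primary-alkyl ketone).** The two ketone substituents differ little in size, so the ee may fall short, and the wrong enantiomer of 3 would later give a remote diastereomer that is hard to remove. The fallback sets out from 1 and comes back at 3. Horner–Wadsworth–Emmons reaction of 1 with triethyl phosphonoacetate (NaH, THF) and separation of the E isomer gives ethyl (2E)-3-methyl-5-(2,6,6-trimethylcyclohex-1-en-1-yl)pent-2-enoate F1. Reduction with i-Bu2AlH gives (2E)-3-methyl-5-(2,6,6-trimethylcyclohex-1-en-1-yl)pent-2-en-1-ol F2. Sharpless asymmetric epoxidation (Ti(Oi-Pr)4, L-(+)-diethyl tartrate, t-BuOOH, CH2Cl2, −20 °C; the ring olefin is not an allylic alcohol and stays) gives [(2S,3S)-3-methyl-3-[2-(2,6,6-trimethylcyclohex-1-en-1-yl)ethyl]oxiran-2-yl]methanol F3. Hydroxyl-directed hydride opening at C2 with NaAlH2(OCH2CH2OMe)2 gives (3S)-3-methyl-5-(2,6,6-trimethylcyclohex-1-en-1-yl)pentane-1,3-diol F4. Oxidation of the primary alcohol only (TEMPO, PhI(OAc)2) gives (3S)-3-hydroxy-3-methyl-5-(2,6,6-trimethylcyclohex-1-en-1-yl)pentanal F5, and methylenation with Ph3P=CH2 at low temperature gives 3.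

**Step 6 (regiochemistry of the alkene–alkyne coupling on an alkyne flanked by two CH2 groups).** If the C–C bond forms at the wrong alkyne carbon, the fallback sets out from 12 and 3 and comes back at 13. Syn-hydrostannation of 12 (Bu3SnH, Mo(CO)3(CNt-Bu)3 cat., THF, 55 °C) puts tin on the carbon next to the silyloxymethyl group and gives (3S,5E)-7-{[tert-butyl(dimethyl)silyl]oxy}-1-(1-ethoxyethoxy)-3-hydroxy-6-(tributylstannyl)hept-5-en-2-one F6. Linear allylic C–H acetoxylation of 3 (Pd(OAc)2 cat., benzoquinone, DMSO/AcOH) gives (2E,4S)-4-hydroxy-4-methyl-6-(2,6,6-trimethylcyclohex-1-en-1-yl)hex-2-en-1-yl acetate F7. Allyl–vinyl Stille coupling of F6 and F7 (Pd(PPh3)4, LiCl, DMF) at the unhindered allyl terminus, with retention at the vinyl carbon, gives 13.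

**Step 7 (ring closure: competing acylation of the tertiary alcohol, or erosion of the stereocentre next to the ketone on heating).** The fallback sets out from 13 and comes back at 17. Esterification of the secondary hydroxyl with diethylphosphonoacetic acid (DCC, DMAP cat., CH2Cl2, 0 °C) gives the diethylphosphonoacetate ester of 13 F8. Intramolecular Horner–Wadsworth–Emmons reaction under Masamune–Roush conditions (LiCl, i-Pr2NEt, MeCN, 0 °C) closes the butenolide to 17.

Further compounds
F1 | step 1 | ethyl (2E)-3-methyl-5-(2,6,6-trimethylcyclohex-1-en-1-yl)pent-2-enoate | CCOC(=O)/C=C(\C)CCC1=C(C)CCCC1(C)C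
F2 | step 1 | (2E)-3-methyl-5-(2,6,6-trimethylcyclohex-1-en-1-yl)pent-2-en-1-ol | OC/C=C(\C)CCC1=C(C)CCCC1(C)C
F3 | step 1 | [(2S,3S)-3-methyl-3-[2-(2,6,6-trimethylcyclohex-1-en-1-yl)ethyl]oxiran-2-yl]methanol | OC[C@@H]1O[C@@]1(C)CCC1=C(C)CCCC1(C)C
F4 | step 1 | (3S)-3-methyl-5-(2,6,6-trimethylcyclohex-1-en-1-yl)pentane-1,3-diol | OCC[C@@](C)(O)CCC1=C(C)CCCC1(C)C
F5 | step 1 | (3S)-3-hydroxy-3-methyl-5-(2,6,6-trimethylcyclohex-1-en-1-yl)pentanal | O=CC[C@@](C)(O)CCC1=C(C)CCCC1(C)C
F6 | step 6 | (3S,5E)-7-{[tert-butyl(dimethyl)silyl]oxy}-1-(1-ethoxyethoxy)-3-hydroxy-6-(tributylstannyl)hept-5-en-2-one | CCOC(C)OCC(=O)[C@@H](O)C/C=C(\CO[Si](C)(C)C(C)(C)C)[Sn](CCCC)(CCCC)CCCC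
F7 | step 6 | (2E,4S)-4-hydroxy-4-methyl-6-(2,6,6-trimethylcyclohex-1-en-1-yl)hex-2-en-1-yl acetate | CC(=O)OC/C=C/[C@@](C)(O)CCC1=C(C)CCCC1(C)C
F8 | step 7 | diethylphosphonoacetate ester of the secondary hydroxyl of 13 | CC1=C(CC[C@](C)(O)/C=C/C/C(=C/C[C@H](OC(=O)CP(=O)(OCC)OCC)C(=O)COC(C)OCC)CO[Si](C)(C)C(C)(C)C)C(C)(C)CCC1
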